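**Plan**

- Retrosynthesis: the five O–benzyl bonds are cut first, then C8–OMe (back through C8–Br to C8–H), then ring C at three bonds at once (O1–C8a, C4–C4a and O1–C2). This leaves a ring A aryne and a ring B 2,3-dimethoxyacrylic acid.
- Enabling feature: ring A holds the carbonyl carbon C4 (on C4a) and the ring oxygen O1 (on C8a) on neighbouring carbons, with the C5 oxygen next to C4a. This is an ortho acyl/oxy pair that one aryne can accept in a single operation, and the C5 alkoxy group fixes the orientation.
- Forward: ring A is built as an ortho-silylaryl triflate from 3,4,5-trihydroxybenzaldehyde (steps 1–5) and ring B as the acid from methyl gallate and methyl methoxyacetate (steps 6–9). Ring C arises when the two are joined (step 10); C8 is then brominated and methoxylated and the benzyl ethers are removed (steps 11–13).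
- Stereochemistry: the target has no stereocentre. The only stereo element on the way, the enol ether geometry of the acid, disappears in the ring closure.

Key step: step 10

Assumption: compounds 14, 15 and 17 are drawn as (E) isomers; a (Z) isomer or a mixture should converge on the same flavone because the geometry is erased when C2 becomes tetrahedral during ring closure. Compound 13 is racemic.

**Route**

Step 1
Reactants: 1 3,4,5-trihydroxybenzaldehyde
Product: 2 3,5-dihydroxy-4-methoxybenzaldehyde
Conditions: MeI (1.1 equiv), Li2CO3, DMF, 40 °C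
Reagents that add atoms: iodomethane, CI
Why: The 4-OH, para to the formyl group, is the most acidic phenol, so a weak carbonate base ionises it alone and a Williamson etherification with one equivalent of iodomethane should occur there selectively.

Step 2
Reactants: 2 3,5-dihydroxy-4-methoxybenzaldehyde
Product: 3 3,5-bis(benzyloxy)-4-methoxybenzaldehyde
Conditions: BnBr (2.3 equiv), K2CO3, DMF, 60 °C
Reagents that add atoms: benzyl bromide, BrCc1ccccc1
Why: Williamson etherification of the two remaining phenols under standard carbonate conditions, to which the aldehyde is inert.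

Step 3
Reactants: 3 3,5-bis(benzyloxy)-4-methoxybenzaldehyde
Product: 5 3,5-bis(benzyloxy)-4-methoxyphenol, via aryl formate 4 (not isolated)
Conditions: mCPBA, CH2Cl2, 0 °C → rt; then K2CO3 (cat.), MeOH, rt
Reagents that add atoms: 3-chloroperoxybenzoic acid, OOC(=O)c1cccc(Cl)c1
Why: Baeyer–Villiger (Dakin-type) oxidation in which the electron-rich trialkoxyaryl group migrates in preference to hydride, followed by base-catalysed methanolysis of the aryl formate.

Step 4
Reactants: 5 3,5-bis(benzyloxy)-4-methoxyphenol
Product: 6 2-bromo-3,5-bis(benzyloxy)-4-methoxyphenol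
Conditions: NBS (1.0 equiv), CH2Cl2, −78 → 0 °C
Reagents that add atoms: N-bromosuccinimide, BrN1C(=O)CCC1=O
Why: Electrophilic aromatic bromination at one of the two equivalent positions ortho to the hydroxyl group, each also ortho or para to a benzyloxy group; one equivalent of NBS at low temperature should stop at the monobromide.

Step 5
Reactants: 6 2-bromo-3,5-bis(benzyloxy)-4-methoxyphenol
Product: 9 3,5-bis(benzyloxy)-4-methoxy-2-(trimethylsilyl)phenyl trifluoromethanesulfonate, via silyl ether 7 (not isolated), via lithium silylphenoxide 8 (not isolated)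
Conditions: HMDS, THF, 70 °C, then evaporate; n-BuLi, THF, −100 → −80 °C; Tf2O, −100 °C → rt
Reagents that add atoms: hexamethyldisilazane, C[Si](C)(C)N[Si](C)(C)C; trifluoromethanesulfonic anhydride, O=S(=O)(OS(=O)(=O)C(F)(F)F)C(F)(F)F
Why: O-silylation, bromine–lithium exchange with retro-Brook 1,3-shift of silicon from oxygen to carbon, and triflation of the resulting phenoxide is the standard one-pot entry to ortho-silylaryl triflates, and exchange at −100 °C should outpace benzylic deprotonation of the benzyl ethers.

Step 6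
Reactants: 10 methyl gallate
Product: 11 methyl 3,4,5-tris(benzyloxy)benzoate
Conditions: BnBr (3.5 equiv), K2CO3, DMF, 60 °C
Reagents that add atoms: benzyl bromide, BrCc1ccccc1
Why: Exhaustive Williamson etherification of the three phenols, a routine protection of gallate esters.

Step 7
Reactants: 11 methyl 3,4,5-tris(benzyloxy)benzoate; 12 methyl methoxyacetate
Product: 13 methyl 2-methoxy-3-oxo-3-[3,4,5-tris(benzyloxy)phenyl]propanoate
Conditions: 12 (2.2 equiv), LiN(iPr)2 (2.2 equiv), THF, −78 °C; then 11, −78 → 0 °C; aq. HCl quench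
Reagents that add atoms: none
Why: Crossed Claisen condensation in which the preformed lithium enolate of methyl methoxyacetate acylates on the non-enolisable benzoate, the second equivalent of enolate deprotonating the β-keto ester and so driving the equilibrium.

Step 8
Reactants: 13 methyl 2-methoxy-3-oxo-3-[3,4,5-tris(benzyloxy)phenyl]propanoate
Product: 14 methyl (E)-2,3-dimethoxy-3-[3,4,5-tris(benzyloxy)phenyl]prop-2-enoate
Conditions: KN(SiMe3)2, THF/DMPU, −78 °C; MeOTf, −78 → 0 °C
Reagents that add atoms: methyl trifluoromethanesulfonate, COS(=O)(=O)C(F)(F)F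
Why: O-alkylation of a β-keto ester enolate, favoured by the dissociated potassium enolate in DMPU, the hard electrophile methyl triflate and the fully substituted α-carbon, which disfavours C-methylation.

Step 9
Reactants: 14 methyl (E)-2,3-dimethoxy-3-[3,4,5-tris(benzyloxy)phenyl]prop-2-enoate
Product: 15 (E)-2,3-dimethoxy-3-[3,4,5-tris(benzyloxy)phenyl]prop-2-enoic acid
Conditions: KOH, THF/MeOH/H2O, 60 °C; then 1 M HCl to pH 4, 0 °C
Reagents that add atoms: potassium hydroxide, [K+].[OH-]
Why: Saponification of the methyl ester, which the β-methoxyacrylate (a vinylogous carbonate) should tolerate, with cold and only mildly acidic work-up to avoid hydrolysis of the enol ether.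

Step 10
Reactants: 15 (E)-2,3-dimethoxy-3-[3,4,5-tris(benzyloxy)phenyl]prop-2-enoic acid; 9 3,5-bis(benzyloxy)-4-methoxy-2-(trimethylsilyl)phenyl trifluoromethanesulfonate
Product: 18 5,7-bis(benzyloxy)-3,6-dimethoxy-2-[3,4,5-tris(benzyloxy)phenyl]-4H-chromen-4-one, via trialkoxybenzyne 16 (not isolated), via hydroxyaryl enone 17 (not isolated)
Conditions: 9 (1.5 equiv), CsF (4 equiv), THF, 125 °C, sealed tube
Reagents that add atoms: none
Why: Fluoride removes the silyl group and triflate departs to give aryne 16; the carboxylate of 15 adds through oxygen at the aryne carbon remote from the benzyloxy group, and the aryl anion formed beside that benzyloxy group attacks its own ester carbonyl and, after C–O scission of the strained adduct, gives the ortho-acyl phenoxide of 17 (O1–C8a and C4–C4a formed). This is the known formal insertion of arynes into the C–O bond of carboxylic acids, which with α,β-unsaturated acids continues by oxa-conjugate closure to chromanones and flavones. Ring C closes 6-endo-trig by addition of the phenoxide to the β-carbon and E1cB loss of methoxide (O1–C2 formed), the long-established chromone closure of ortho-hydroxyaryl β-alkoxy enones, so the flavone oxidation level and the 3-methoxy group arrive together. No stereocentre is formed, and the enol ether geometry is erased at the tetrahedral C2 stage. The step needs regioselective addition to the aryne, secured by the inductive effect of the single flanking alkoxy group (attack at the distal carbon, anion ortho to OBn), which is why C8 is kept as C–H. It also needs acyl transfer to outrun protonation or conjugate attack of the aryl anion, which the high temperature, excess CsF and the in-plane orientation of the aryl anion lone pair should favour.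

Step 11
Reactants: 18 5,7-bis(benzyloxy)-3,6-dimethoxy-2-[3,4,5-tris(benzyloxy)phenyl]-4H-chromen-4-one
Product: 19 5,7-bis(benzyloxy)-8-bromo-3,6-dimethoxy-2-[3,4,5-tris(benzyloxy)phenyl]-4H-chromen-4-one
Conditions: NBS (1.05 equiv), DMF, 0 °C → rt, dark
Reagents that add atoms: N-bromosuccinimide, BrN1C(=O)CCC1=O
Why: Electrophilic aromatic bromination at C8, the only unsubstituted ring A carbon, activated by O1 and the C7 oxygen (ortho) and the C5 oxygen (para), whereas the ring B positions are less activated and shielded by the twisted chromone.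

Step 12
Reactants: 19 5,7-bis(benzyloxy)-8-bromo-3,6-dimethoxy-2-[3,4,5-tris(benzyloxy)phenyl]-4H-chromen-4-one
Product: 20 5,7-bis(benzyloxy)-3,6,8-trimethoxy-2-[3,4,5-tris(benzyloxy)phenyl]-4H-chromen-4-one
Conditions: NaOMe (10 equiv), CuBr (0.2 equiv), DMF/MeOH, 110 °C
Reagents that add atoms: sodium methoxide, [Na+].[O-]C
Why: Ullmann-type copper-catalysed substitution of an aryl bromide by methoxide, a standard conversion of 8-bromoflavones into 8-methoxyflavones, under which benzyl and methyl ethers are inert.

Step 13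
Reactants: 20 5,7-bis(benzyloxy)-3,6,8-trimethoxy-2-[3,4,5-tris(benzyloxy)phenyl]-4H-chromen-4-one
Product: 21 5,7,3',4',5'-pentahydroxy-3,6,8-trimethoxyflavone
Conditions: H2 (1 atm), 10% Pd/C, THF/MeOH, rt, degassed solvents
Reagents that add atoms: none
Why: Heterogeneous palladium-catalysed hydrogenolysis cleaves all five benzylic C–O bonds, while the methyl ethers and the tetrasubstituted C2=C3 bond of the chromone should not be reduced at 1 atm; the oxidation-prone pyrogallol product is handled under argon.

**Compound list**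

1 | 3,4,5-trihydroxybenzaldehyde | O=Cc1cc(O)c(O)c(O)c1 | starting material
2 | 3,5-dihydroxy-4-methoxybenzaldehyde | COc1c(O)cc(C=O)cc1O | intermediate
3 | 3,5-bis(benzyloxy)-4-methoxybenzaldehyde | COc1c(OCc2ccccc2)cc(C=O)cc1OCc1ccccc1 | intermediate
4 | 3,5-bis(benzyloxy)-4-methoxyphenyl formate (not isolated) | COc1c(OCc2ccccc2)cc(OC=O)cc1OCc1ccccc1 | intermediate
5 | 3,5-bis(benzyloxy)-4-methoxyphenol | COc1c(OCc2ccccc2)cc(O)cc1OCc1ccccc1 | intermediate
6 | 2-bromo-3,5-bis(benzyloxy)-4-methoxyphenol | COc1c(OCc2ccccc2)cc(O)c(Br)c1OCc1ccccc1 | intermediate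
7 | [2-bromo-3,5-bis(benzyloxy)-4-methoxyphenoxy]trimethylsilane (not isolated) | COc1c(OCc2ccccc2)cc(O[Si](C)(C)C)c(Br)c1OCc1ccccc1 | intermediate
8 | lithium 3,5-bis(benzyloxy)-4-methoxy-2-(trimethylsilyl)phenoxide (not isolated) | [Li+].COc1c(OCc2ccccc2)cc([O-])c([Si](C)(C)C)c1OCc1ccccc1 | intermediate
9 | 3,5-bis(benzyloxy)-4-methoxy-2-(trimethylsilyl)phenyl trifluoromethanesulfonate | COc1c(OCc2ccccc2)cc(OS(=O)(=O)C(F)(F)F)c([Si](C)(C)C)c1OCc1ccccc1 | intermediate
10 | methyl gallate | COC(=O)c1cc(O)c(O)c(O)c1 | starting material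
11 | methyl 3,4,5-tris(benzyloxy)benzoate | COC(=O)c1cc(OCc2ccccc2)c(OCc2ccccc2)c(OCc2ccccc2)c1 | intermediate
12 | methyl methoxyacetate | COCC(=O)OC | starting material
13 | methyl 2-methoxy-3-oxo-3-[3,4,5-tris(benzyloxy)phenyl]propanoate (racemic) | COC(=O)C(OC)C(=O)c1cc(OCc2ccccc2)c(OCc2ccccc2)c(OCc2ccccc2)c1 | intermediate
14 | methyl (E)-2,3-dimethoxy-3-[3,4,5-tris(benzyloxy)phenyl]prop-2-enoate | CO/C(c1cc(OCc2ccccc2)c(OCc2ccccc2)c(OCc2ccccc2)c1)=C(/OC)C(=O)OC | intermediate
15 | (E)-2,3-dimethoxy-3-[3,4,5-tris(benzyloxy)phenyl]prop-2-enoic acid | CO/C(c1cc(OCc2ccccc2)c(OCc2ccccc2)c(OCc2ccccc2)c1)=C(/OC)C(=O)O | intermediate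
16 | 3,5-bis(benzyloxy)-4-methoxybenzyne (1,2-didehydro arene, not isolated) | COC1=C(OCc2ccccc2)C#CC=C1OCc1ccccc1 | intermediate
17 | (E)-1-[2,4-bis(benzyloxy)-6-hydroxy-3-methoxyphenyl]-2,3-dimethoxy-3-[3,4,5-tris(benzyloxy)phenyl]prop-2-en-1-one (formed as its phenoxide, not isolated) | CO/C(c1cc(OCc2ccccc2)c(OCc2ccccc2)c(OCc2ccccc2)c1)=C(/OC)C(=O)c1c(O)cc(OCc2ccccc2)c(OC)c1OCc1ccccc1 | intermediate
18 | 5,7-bis(benzyloxy)-3,6-dimethoxy-2-[3,4,5-tris(benzyloxy)phenyl]-4H-chromen-4-one | COc1c(OCc2ccccc2)cc2oc(-c3cc(OCc4ccccc4)c(OCc4ccccc4)c(OCc4ccccc4)c3)c(OC)c(=O)c2c1OCc1ccccc1 | intermediate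
19 | 5,7-bis(benzyloxy)-8-bromo-3,6-dimethoxy-2-[3,4,5-tris(benzyloxy)phenyl]-4H-chromen-4-one | COc1c(OCc2ccccc2)c(Br)c2oc(-c3cc(OCc4ccccc4)c(OCc4ccccc4)c(OCc4ccccc4)c3)c(OC)c(=O)c2c1OCc1ccccc1 | intermediate
20 | 5,7-bis(benzyloxy)-3,6,8-trimethoxy-2-[3,4,5-tris(benzyloxy)phenyl]-4H-chromen-4-one | COc1c(OCc2ccccc2)c(OC)c2oc(-c3cc(OCc4ccccc4)c(OCc4ccccc4)c(OCc4ccccc4)c3)c(OC)c(=O)c2c1OCc1ccccc1 | intermediate
21 | 5,7,3',4',5'-pentahydroxy-3,6,8-trimethoxyflavone | COc1c(O)c(OC)c2oc(-c3cc(O)c(O)c(O)c3)c(OC)c(=O)c2c1O | target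

**Step count**

Total: 13 steps. Longest linear sequence: 9 steps (steps 1–5, then 10–13); the ring B branch (steps 6–9) joins at step 10.

**Steps most likely to fail**

Step 10 (aryne insertion and ring closure). The aryl anion may be protonated by the bifluoride generated from the acid before the acyl group migrates, so that the sequence stops at simple O-arylation. Liberated methoxide may also consume the aryne. The fallback sets out from bromophenol 6 and acid 15. Esterification (EDC·HCl, DMAP, CH2Cl2) should give 2-bromo-3,5-bis(benzyloxy)-4-methoxyphenyl (E)-2,3-dimethoxy-3-[3,4,5-tris(benzyloxy)phenyl]prop-2-enoate F1. Bromine–lithium exchange (n-BuLi, THF, −100 °C) then generates the same ortho-aryl anion at a fixed position under aprotic conditions. The known exchange-triggered anionic Fries-type shift of the acyl group from oxygen to carbon should deliver the phenoxide of 17. Closure with TsOH in MeOH at 50 °C returns to the route at 18.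

Step 8 (enolate O-methylation). Alkylation may take place through carbon to give the quaternary α-methyl keto ester, or give a mixture that is hard to separate. The fallback sets out from 13. Acid-catalysed ketalisation (HC(OMe)3, cat. TsOH, MeOH, 60 °C) should give methyl 2,3,3-trimethoxy-3-[3,4,5-tris(benzyloxy)phenyl]propanoate F2. Elimination of methanol on heating in toluene with pyridinium tosylate, with removal of methanol, returns to the route at 14.

Step 12 (copper-catalysed methoxylation). The hindered C8 bromide, flanked by O1 and the C7 benzyloxy group, may undergo protodebromination, or methoxide may open the pyranone ring at 110 °C. The fallback sets out from 19. Miyaura borylation (B2pin2, Pd(OAc)2/SPhos, KOAc, dioxane, 90 °C) should give 5,7-bis(benzyloxy)-3,6-dimethoxy-8-(4,4,5,5-tetramethyl-1,3,2-dioxaborolan-2-yl)-2-[3,4,5-tris(benzyloxy)phenyl]-4H-chromen-4-one F3. Oxidation of the C–B bond (NaBO3·4H2O, THF/H2O, rt) should give 5,7-bis(benzyloxy)-8-hydroxy-3,6-dimethoxy-2-[3,4,5-tris(benzyloxy)phenyl]-4H-chromen-4-one F4. Williamson methylation (MeI, K2CO3, acetone, 50 °C) returns to the route at 20.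

**Further compounds**

F1 | step 10 | 2-bromo-3,5-bis(benzyloxy)-4-methoxyphenyl (E)-2,3-dimethoxy-3-[3,4,5-tris(benzyloxy)phenyl]prop-2-enoate | CO/C(c1cc(OCc2ccccc2)c(OCc2ccccc2)c(OCc2ccccc2)c1)=C(/OC)C(=O)Oc1cc(OCc2ccccc2)c(OC)c(OCc2ccccc2)c1Br
F2 | step 8 | methyl 2,3,3-trimethoxy-3-[3,4,5-tris(benzyloxy)phenyl]propanoate (racemic) | COC(=O)C(OC)C(OC)(OC)c1cc(OCc2ccccc2)c(OCc2ccccc2)c(OCc2ccccc2)c1
F3 | step 12 | 5,7-bis(benzyloxy)-3,6-dimethoxy-8-(4,4,5,5-tetramethyl-1,3,2-dioxaborolan-2-yl)-2-[3,4,5-tris(benzyloxy)phenyl]-4H-chromen-4-one | COc1c(OCc2ccccc2)c(B5OC(C)(C)C(C)(C)O5)c2oc(-c3cc(OCc4ccccc4)c(OCc4ccccc4)c(OCc4ccccc4)c3)c(OC)c(=O)c2c1OCc1ccccc1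
F4 | step 12 | 5,7-bis(benzyloxy)-8-hydroxy-3,6-dimethoxy-2-[3,4,5-tris(benzyloxy)phenyl]-4H-chromen-4-one | COc1c(OCc2ccccc2)c(O)c2oc(-c3cc(OCc4ccccc4)c(OCc4ccccc4)c(OCc4ccccc4)c3)c(OC)c(=O)c2c1OCc1ccccc1
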